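The pyranone (ring C) is made last, by ring transposition and not by C–C bond formation. The 2'-OH of the target sits on ring B next to C1', so O2' can reach C2 just as O1 can. The route therefore first ties O2' to C2 as a furan, building C2–C3–C1' as a 3-aroylfuro[3,2-g]chromene. In the key step the only free ortho-phenol of the aroyl ring adds to furan C2 and the furan opens. This one operation closes ring C (O1–C2), releases the 2'-OH and fixes the prenyl at C6, not C8. The precursor is a (6-hydroxy-2,4-bis-MOM-oxy-3-prenylphenyl)(7,7-dimethylfurochromen-3-yl) ketone, unmasked in the flask from its THP ether.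

Key step: step 11

Remark: the target SMILES has no stereocentre, so "single enantiomer" is taken as the single achiral compound. Stereogenic atoms occur only in intermediates 7, 17, 18, 19 and 21, which are racemic, and all are erased before the end.

Step 1
Reactants: 1 4-bromoresorcinol; 2 3-methylbut-2-enoic acid
Product: 3 6-bromo-7-hydroxy-2,2-dimethylchroman-4-one
Conditions: P2O5/MsOH (Eaton's reagent, as medium), 70 °C
Reagents that add atoms: none
Why: Friedel–Crafts acylation by the mixed anhydride of 2 at the only activated, unhindered carbon of 1 (ortho to one OH, para to the other) followed by oxa-Michael closure should give the 2,2-dimethylchroman-4-one, so the bromine that marks the future C1' enforces the linear ring fusion of ring B.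

Step 2
Reactants: 3 6-bromo-7-hydroxy-2,2-dimethylchroman-4-one; 4 ethyl propiolate
Product: 5 ethyl (E)-3-[(6-bromo-2,2-dimethyl-4-oxochroman-7-yl)oxy]prop-2-enoate
Conditions: DABCO (10 mol%), CH2Cl2, 0 °C to rt
Reagents that add atoms: none
Why: DABCO-catalysed oxa-Michael addition of the acidic phenol (para to the ketone) to the propiolate should give the E β-aryloxyacrylate, which places the future C2 on O2' and the future C3 within reach of the C–Br carbon.

Step 3
Reactants: 5 ethyl (E)-3-[(6-bromo-2,2-dimethyl-4-oxochroman-7-yl)oxy]prop-2-enoate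
Product: 6 ethyl 7,7-dimethyl-5-oxo-6,7-dihydro-5H-furo[3,2-g]chromene-3-carboxylate
Conditions: Pd(OAc)2 (5 mol%), PPh3 (10 mol%), Et3N (2 equiv), DMF, 110 °C
Reagents that add atoms: none
Why: Intramolecular Heck-type cyclisation of a 2-bromoaryl β-aryloxyacrylate (oxidative addition, C–C bond formation at the acrylate α-carbon, loss of HBr) is a standard entry to benzofuran-3-carboxylates and here forms the C3–C1' bond of the target within the temporary O2'–C2 tether.

Step 4
Reactants: 6 ethyl 7,7-dimethyl-5-oxo-6,7-dihydro-5H-furo[3,2-g]chromene-3-carboxylate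
Product: 8 ethyl 7,7-dimethyl-7H-furo[3,2-g]chromene-3-carboxylate, via ethyl 5-hydroxy-7,7-dimethyl-6,7-dihydro-5H-furo[3,2-g]chromene-3-carboxylate 7 (not isolated)
Conditions: NaBH4, MeOH/THF, 0 °C to rt; aqueous work-up; then p-TsOH·H2O (5 mol%), toluene, 80 °C
Reagents that add atoms: none
Why: Borohydride reduces the aryl ketone but not the vinylogous carbonate ester, and acid-catalysed E1 dehydration of the benzylic, oxygen-stabilised alcohol should give the 2,2-dimethylchromene (standard chromanone-to-chromene sequence).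

Step 5
Reactants: 8 ethyl 7,7-dimethyl-7H-furo[3,2-g]chromene-3-carboxylate
Product: 9 N-methoxy-N,7,7-trimethyl-7H-furo[3,2-g]chromene-3-carboxamide
Conditions: MeNHOMe·HCl (1.5 equiv), i-PrMgCl (3 equiv), THF, −20 to 0 °C
Reagents that add atoms: N,O-dimethylhydroxylamine hydrochloride, CNOC.Cl
Why: Aminolysis of the ester by the chloromagnesium amide of N,O-dimethylhydroxylamine (Weinreb amide formation) proceeds at low temperature, where the chromene and the benzofuran C2–H are not attacked.

Step 6
Reactants: 10 resorcinol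
Product: 11 1,3-bis(methoxymethoxy)benzene
Conditions: NaH (2.5 equiv), MOMCl (2.4 equiv), DMF, 0 °C to rt
Reagents that add atoms: chloromethyl methyl ether (MOMCl), COCCl
Why: O-alkylation of the bis-phenoxide with MOMCl (Williamson-type acetal formation) installs the two groups that later direct both metalations and survive every basic step.

Step 7
Reactants: 11 1,3-bis(methoxymethoxy)benzene; 12 prenyl bromide (1-bromo-3-methylbut-2-ene)
Product: 14 1,3-bis(methoxymethoxy)-2-(3-methylbut-2-en-1-yl)benzene, via [2,6-bis(methoxymethoxy)phenyl]lithium 13 (not isolated)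
Conditions: n-BuLi (1.1 equiv), THF, 0 °C to rt; then 12, −78 °C to rt
Reagents that add atoms: none
Why: Directed ortho-metalation at the carbon between the two OMOM groups gives 13, which should be alkylated at the primary carbon of prenyl bromide (SN2) to place the prenyl group between the future O5 and O7.

Step 8
Reactants: 14 1,3-bis(methoxymethoxy)-2-(3-methylbut-2-en-1-yl)benzene
Product: 16 3,5-bis(methoxymethoxy)-4-(3-methylbut-2-en-1-yl)phenol, via 2-[3,5-bis(methoxymethoxy)-4-(3-methylbut-2-en-1-yl)phenyl]-4,4,5,5-tetramethyl-1,3,2-dioxaborolane 15 (not isolated)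
Conditions: [Ir(OMe)(cod)]2 (1.5 mol%), dtbpy (3 mol%), B2pin2 (0.55 equiv), THF, 70 °C; then 30% H2O2, aq NaOH, 0 °C to rt
Reagents that add atoms: hydrogen peroxide, OO (the phenol oxygen); bis(pinacolato)diboron, CC1(C)OB(OC1(C)C)B1OC(C)(C)C(C)(C)O1 (boron of intermediate 15 only)
Why: Sterically controlled iridium-catalysed C–H borylation should take the only ring C–H that has no ortho substituent (para to the prenyl group), and alkaline peroxide then oxidises the C–B bond to the phenol without epoxidising the trisubstituted alkene (one-pot borylation/oxidation).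

Step 9
Reactants: 16 3,5-bis(methoxymethoxy)-4-(3-methylbut-2-en-1-yl)phenol
Product: 17 2-[3,5-bis(methoxymethoxy)-4-(3-methylbut-2-en-1-yl)phenoxy]tetrahydro-2H-pyran (racemic)
Conditions: 3,4-dihydro-2H-pyran (1.5 equiv), PPTS (5 mol%), CH2Cl2, rt
Reagents that add atoms: 3,4-dihydro-2H-pyran, C1CCOC=C1
Why: Acid-catalysed addition of the phenol to the enol ether (tetrahydropyranylation) marks the future O1 with an acetal that is far more labile than MOM yet still a metalation-directing group.

Step 10
Reactants: 17 2-[3,5-bis(methoxymethoxy)-4-(3-methylbut-2-en-1-yl)phenoxy]tetrahydro-2H-pyran; 9 N-methoxy-N,7,7-trimethyl-7H-furo[3,2-g]chromene-3-carboxamide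
Product: 19 (7,7-dimethyl-7H-furo[3,2-g]chromen-3-yl)[2,4-bis(methoxymethoxy)-3-(3-methylbut-2-en-1-yl)-6-(tetrahydro-2H-pyran-2-yloxy)phenyl]methanone (racemic), via [2,4-bis(methoxymethoxy)-3-(3-methylbut-2-en-1-yl)-6-(tetrahydro-2H-pyran-2-yloxy)phenyl]lithium 18 (not isolated)
Conditions: n-BuLi (1.1 equiv), TMEDA, THF, −20 to 0 °C; then 9, −78 to 0 °C; aq NH4Cl
Reagents that add atoms: none
Why: Both remaining ring C–H bonds of 17 are equivalent and flanked by two acetal oxygens, so cooperative directed ortho-metalation should give 18, whose acylation by the Weinreb amide stops at the ketone because of the chelated tetrahedral intermediate.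

Step 11
Reactants: 19 (7,7-dimethyl-7H-furo[3,2-g]chromen-3-yl)[2,4-bis(methoxymethoxy)-3-(3-methylbut-2-en-1-yl)-6-(tetrahydro-2H-pyran-2-yloxy)phenyl]methanone
Product: 22 3-(7-hydroxy-2,2-dimethyl-2H-chromen-6-yl)-5,7-bis(methoxymethoxy)-6-(3-methylbut-2-en-1-yl)-4H-chromen-4-one, via (7,7-dimethyl-7H-furo[3,2-g]chromen-3-yl)[6-hydroxy-2,4-bis(methoxymethoxy)-3-(3-methylbut-2-en-1-yl)phenyl]methanone 20 (not isolated), via the potassium enolate of the oxa-Michael adduct (ring A oxygen bonded to the former furan C2, now an acetal carbon) 21 (not isolated)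
Conditions: PPTS (0.2 equiv), MeOH/THF, rt; then K2CO3 (0.5 equiv), rt to 40 °C; aq NH4Cl
Reagents that add atoms: none
Why: Mild methanolysis cleaves only the aryl THP acetal, giving 20 with a single free phenol on the aroyl ring; its phenoxide adds to C2 of the 3-acylbenzofuran (a vinylogous ester) and the enolate 21 then expels the ring B oxygen by E1cB cleavage of the furan C2–O bond, which turns the furan into the pyranone and sets the 2'-OH free. The closest known reaction is the ring-opening/cyclisation of 3-(2-hydroxybenzoyl)benzofurans to 2'-hydroxyisoflavones, of which this is a base-triggered case. Ring C closes in a 6-endo-trig oxa-Michael mode and no stereocentre is formed, since the acetal carbon of 21 returns to sp2. The selectivity needed is the choice of the ortho oxygen that becomes O1: the oxygen beside the ring C–H is the only free one and the oxygen beside the prenyl group stays a MOM ether, so the prenyl group can only end at C6. The reaction should be driven by the exchange of a twisted, di-ortho-substituted diaryl ketone for a planar chromone conjugated with ring A, with the new 2'-OH hydrogen-bonded to C4=O. The MOM ethers, the prenyl group and the chromene are inert to PPTS in methanol at room temperature and to carbonate.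

Step 12
Reactants: 22 3-(7-hydroxy-2,2-dimethyl-2H-chromen-6-yl)-5,7-bis(methoxymethoxy)-6-(3-methylbut-2-en-1-yl)-4H-chromen-4-one
Product: 23 Krausianone 2, 5,7-dihydroxy-3-(7-hydroxy-2,2-dimethyl-2H-chromen-6-yl)-6-(3-methylbut-2-en-1-yl)-4H-chromen-4-one
Conditions: 3 M aq HCl/MeOH (1:4), 50 °C
Reagents that add atoms: none
Why: Acid-catalysed acetal methanolysis removes both MOM groups (the chelated 5-O-MOM first) under dilute, warm conditions of the kind commonly used for prenylated and pyrano-fused isoflavones, which should leave the prenyl group and the chromene intact.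

Compound list
1 | 4-bromoresorcinol | Oc1ccc(Br)c(O)c1 | starting material
2 | 3-methylbut-2-enoic acid | CC(C)=CC(=O)O | starting material
3 | 6-bromo-7-hydroxy-2,2-dimethylchroman-4-one | CC1(C)CC(=O)c2cc(Br)c(O)cc2O1 | intermediate
4 | ethyl propiolate | CCOC(=O)C#C | starting material
5 | ethyl (E)-3-[(6-bromo-2,2-dimethyl-4-oxochroman-7-yl)oxy]prop-2-enoate | CCOC(=O)/C=C/Oc1cc2OC(C)(C)CC(=O)c2cc1Br | intermediate
6 | ethyl 7,7-dimethyl-5-oxo-6,7-dihydro-5H-furo[3,2-g]chromene-3-carboxylate | CCOC(=O)c1coc2cc3OC(C)(C)CC(=O)c3cc12 | intermediate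
7 | ethyl 5-hydroxy-7,7-dimethyl-6,7-dihydro-5H-furo[3,2-g]chromene-3-carboxylate (racemic) | CCOC(=O)c1coc2cc3OC(C)(C)CC(O)c3cc12 | intermediate
8 | ethyl 7,7-dimethyl-7H-furo[3,2-g]chromene-3-carboxylate | CCOC(=O)c1coc2cc3OC(C)(C)C=Cc3cc12 | intermediate
9 | N-methoxy-N,7,7-trimethyl-7H-furo[3,2-g]chromene-3-carboxamide | CON(C)C(=O)c1coc2cc3OC(C)(C)C=Cc3cc12 | intermediate
10 | resorcinol | Oc1cccc(O)c1 | starting material
11 | 1,3-bis(methoxymethoxy)benzene | COCOc1cccc(OCOC)c1 | intermediate
12 | prenyl bromide (1-bromo-3-methylbut-2-ene) | CC(C)=CCBr | starting material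
13 | [2,6-bis(methoxymethoxy)phenyl]lithium | [Li]c1c(OCOC)cccc1OCOC | intermediate
14 | 1,3-bis(methoxymethoxy)-2-(3-methylbut-2-en-1-yl)benzene | COCOc1cccc(OCOC)c1CC=C(C)C | intermediate
15 | 2-[3,5-bis(methoxymethoxy)-4-(3-methylbut-2-en-1-yl)phenyl]-4,4,5,5-tetramethyl-1,3,2-dioxaborolane | COCOc1cc(B2OC(C)(C)C(C)(C)O2)cc(OCOC)c1CC=C(C)C | intermediate
16 | 3,5-bis(methoxymethoxy)-4-(3-methylbut-2-en-1-yl)phenol | COCOc1cc(O)cc(OCOC)c1CC=C(C)C | intermediate
17 | 2-[3,5-bis(methoxymethoxy)-4-(3-methylbut-2-en-1-yl)phenoxy]tetrahydro-2H-pyran (racemic) | COCOc1cc(OC2CCCCO2)cc(OCOC)c1CC=C(C)C | intermediate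
18 | [2,4-bis(methoxymethoxy)-3-(3-methylbut-2-en-1-yl)-6-(tetrahydro-2H-pyran-2-yloxy)phenyl]lithium (racemic) | [Li]c1c(OC2CCCCO2)cc(OCOC)c(CC=C(C)C)c1OCOC | intermediate
19 | (7,7-dimethyl-7H-furo[3,2-g]chromen-3-yl)[2,4-bis(methoxymethoxy)-3-(3-methylbut-2-en-1-yl)-6-(tetrahydro-2H-pyran-2-yloxy)phenyl]methanone (racemic) | COCOc1cc(OC2CCCCO2)c(C(=O)c2coc3cc4OC(C)(C)C=Cc4cc23)c(OCOC)c1CC=C(C)C | intermediate
20 | (7,7-dimethyl-7H-furo[3,2-g]chromen-3-yl)[6-hydroxy-2,4-bis(methoxymethoxy)-3-(3-methylbut-2-en-1-yl)phenyl]methanone | COCOc1cc(O)c(C(=O)c2coc3cc4OC(C)(C)C=Cc4cc23)c(OCOC)c1CC=C(C)C | intermediate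
21 | potassium enolate of the oxa-Michael adduct (racemic at the acetal carbon, the former furan C2) | COCOc1cc2OC3Oc4cc5OC(C)(C)C=Cc5cc4C3=C([O-])c2c(OCOC)c1CC=C(C)C.[K+] | intermediate
22 | 3-(7-hydroxy-2,2-dimethyl-2H-chromen-6-yl)-5,7-bis(methoxymethoxy)-6-(3-methylbut-2-en-1-yl)-4H-chromen-4-one | COCOc1cc2occ(-c3cc4C=CC(C)(C)Oc4cc3O)c(=O)c2c(OCOC)c1CC=C(C)C | intermediate
23 | Krausianone 2 | CC(C)=CCc1c(O)cc2occ(-c3cc4c(cc3O)OC(C)(C)C=C4)c(=O)c2c1O | target

Total step count: 12. Longest linear sequence: 8 steps (steps 1–5, 10, 11, 12); the ring A branch (steps 6–9) joins at step 10.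

Steps most likely to fail

Step 11 (key step). The transposition may stop at an unfavourable equilibrium between the furan-closed and the pyranone-closed form, or the new pyranone may be reopened at C2 by methoxide. The fallback sets out from 19 and comes back at 23. It excises the furan C2 carbon and re-installs it once O2' is blocked, which is the classical deoxybenzoin route with full control of the two phenols. Aqueous KOH in ethanol at 80 °C should hydrolyse the vinylogous ester of 19 and deformylate the β-ketoaldehyde by retro-Claisen cleavage. This gives the deoxybenzoin 1-[2,4-bis(methoxymethoxy)-3-(3-methylbut-2-en-1-yl)-6-(tetrahydro-2H-pyran-2-yloxy)phenyl]-2-(7-hydroxy-2,2-dimethyl-2H-chromen-6-yl)ethan-1-one F1. MOMCl/DIPEA in CH2Cl2 caps the ring B phenol to give the MOM ether F2, and PPTS in MeOH frees the ring A phenol to give the hydroxy ketone F3. DMF dimethyl acetal in toluene at 90 °C gives the enaminone F4, which closes with loss of dimethylamine to the tris-MOM isoflavone F5. The HCl/MeOH conditions of step 12 then remove three MOM groups and give 23.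

Step 10. Proton transfer may win over C–C bond formation: lateral metalation at the benzylic/allylic CH2 of 17, or deprotonation of the benzofuran C2–H of 9 by 18, would return starting materials. The fallback sets out from 16 and 9 and comes back at 19. Iodination of 16 (I2, NaHCO3, THF/H2O, 0 °C; the two open ring positions are equivalent) gives 2-iodo-3,5-bis(methoxymethoxy)-4-(3-methylbut-2-en-1-yl)phenol F6, and DHP/PPTS gives its THP ether F7. Iodine–magnesium exchange (i-PrMgCl·LiCl, THF, −20 °C) fixes the metalation site and gives the arylmagnesium chloride F8. This adds to 7,7-dimethyl-7H-furo[3,2-g]chromene-3-carbaldehyde F9 (from 9 with DIBAL-H, THF, −78 °C), an electrophile that is attacked much faster than it is deprotonated. The diarylmethanol F10 is oxidised with MnO2 in CH2Cl2 to 19.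

Step 12. Under protic acid the prenyl group may cyclise onto the freed 5-OH or 7-OH (chroman formation), or methanol may add to the electron-rich chromene double bond, before both acetals are gone. The fallback sets out from 22 and comes back at 23. It exchanges the acetals for silyl ethers without protic acid: TESOTf/2,2'-bipyridyl in CH2Cl2 (0 °C to rt) should convert both aryl MOM ethers into TES ethers and silylate the 2'-OH. This gives 3-[2,2-dimethyl-7-(triethylsilyloxy)-2H-chromen-6-yl]-6-(3-methylbut-2-en-1-yl)-5,7-bis(triethylsilyloxy)-4H-chromen-4-one F11, and buffered fluoride (TBAF/AcOH, THF, 0 °C) then gives 23.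

Further compounds
F1 | step 11 | 1-[2,4-bis(methoxymethoxy)-3-(3-methylbut-2-en-1-yl)-6-(tetrahydro-2H-pyran-2-yloxy)phenyl]-2-(7-hydroxy-2,2-dimethyl-2H-chromen-6-yl)ethan-1-one (racemic) | COCOc1cc(OC2CCCCO2)c(C(=O)Cc2cc3C=CC(C)(C)Oc3cc2O)c(OCOC)c1CC=C(C)C
F2 | step 11 | 1-[2,4-bis(methoxymethoxy)-3-(3-methylbut-2-en-1-yl)-6-(tetrahydro-2H-pyran-2-yloxy)phenyl]-2-[7-(methoxymethoxy)-2,2-dimethyl-2H-chromen-6-yl]ethan-1-one (racemic) | COCOc1cc(OC2CCCCO2)c(C(=O)Cc2cc3C=CC(C)(C)Oc3cc2OCOC)c(OCOC)c1CC=C(C)C
F3 | step 11 | 1-[6-hydroxy-2,4-bis(methoxymethoxy)-3-(3-methylbut-2-en-1-yl)phenyl]-2-[7-(methoxymethoxy)-2,2-dimethyl-2H-chromen-6-yl]ethan-1-one | COCOc1cc(O)c(C(=O)Cc2cc3C=CC(C)(C)Oc3cc2OCOC)c(OCOC)c1CC=C(C)C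
F4 | step 11 | 3-(dimethylamino)-1-[6-hydroxy-2,4-bis(methoxymethoxy)-3-(3-methylbut-2-en-1-yl)phenyl]-2-[7-(methoxymethoxy)-2,2-dimethyl-2H-chromen-6-yl]prop-2-en-1-one | COCOc1cc(O)c(C(=O)C(=CN(C)C)c2cc3C=CC(C)(C)Oc3cc2OCOC)c(OCOC)c1CC=C(C)C
F5 | step 11 | 5,7-bis(methoxymethoxy)-3-[7-(methoxymethoxy)-2,2-dimethyl-2H-chromen-6-yl]-6-(3-methylbut-2-en-1-yl)-4H-chromen-4-one | COCOc1cc2occ(-c3cc4C=CC(C)(C)Oc4cc3OCOC)c(=O)c2c(OCOC)c1CC=C(C)C
F6 | step 10 | 2-iodo-3,5-bis(methoxymethoxy)-4-(3-methylbut-2-en-1-yl)phenol | COCOc1cc(O)c(I)c(OCOC)c1CC=C(C)C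
F7 | step 10 | 2-[2-iodo-3,5-bis(methoxymethoxy)-4-(3-methylbut-2-en-1-yl)phenoxy]tetrahydro-2H-pyran (racemic) | COCOc1cc(OC2CCCCO2)c(I)c(OCOC)c1CC=C(C)C
F8 | step 10 | [2,4-bis(methoxymethoxy)-3-(3-methylbut-2-en-1-yl)-6-(tetrahydro-2H-pyran-2-yloxy)phenyl]magnesium chloride (racemic) | COCOc1cc(OC2CCCCO2)c([Mg]Cl)c(OCOC)c1CC=C(C)C
F9 | step 10 | 7,7-dimethyl-7H-furo[3,2-g]chromene-3-carbaldehyde | O=Cc1coc2cc3OC(C)(C)C=Cc3cc12
F10 | step 10 | [2,4-bis(methoxymethoxy)-3-(3-methylbut-2-en-1-yl)-6-(tetrahydro-2H-pyran-2-yloxy)phenyl](7,7-dimethyl-7H-furo[3,2-g]chromen-3-yl)methanol (mixture of diastereomers) | COCOc1cc(OC2CCCCO2)c(C(O)c2coc3cc4OC(C)(C)C=Cc4cc23)c(OCOC)c1CC=C(C)C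
F11 | step 12 | 3-[2,2-dimethyl-7-(triethylsilyloxy)-2H-chromen-6-yl]-6-(3-methylbut-2-en-1-yl)-5,7-bis(triethylsilyloxy)-4H-chromen-4-one | CC[Si](CC)(CC)Oc1cc2occ(-c3cc4C=CC(C)(C)Oc4cc3O[Si](CC)(CC)CC)c(=O)c2c(O[Si](CC)(CC)CC)c1CC=C(C)C
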